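**Retrosynthetic overview**

1. Target ⇐ acylation of the 6β‑OH with the veratroyl unit ⇐ 6β‑OH‑directed 8β,9β‑epoxidation ⇐ selective 2‑O‑acetylation of an all‑syn 2β,4β,6β‑triol.
2. Triol ⇐ zinc‑chelate reduction of a 4β‑hydroxy‑2,6‑diketone; the C4 tertiary carbinol templates both new carbinol centres.
3. Seven‑membered ring (formed second) ⇐ ring‑closing metathesis across C8=C9; its two arms (C1 allyl, C5 acyl‑anion unit carrying a 2‑methylallyl group) are set trans by Michael addition/enolate allylation of a 4‑hydroxy‑4‑isopropyl‑2‑methylcyclopentenone.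
4. Five‑membered ring (formed first) ⇐ aldol condensation of a γ‑keto aldehyde; the C4–O bond, the only stereocentre set by a catalyst, comes from an amine‑catalysed enantioselective γ‑oxygenation of that cyclopentenone with O2 (key step).
5. The other six stereocentres are relayed from that carbinol: C5 and C1 in the coupling, C2 and C6 by chelation, C8 and C9 by the directed epoxidation.

Assumption: the stereochemistry is taken exactly as written in the SMILES (trans ring fusion; acetate, tertiary OH, veratrate and epoxide oxygen all on the face of the angular methyl).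

Convention: daucane numbering is used throughout, also for monocyclic precursors. C1 is the ring‑fusion carbon with the angular methyl; C2, C3, C4 (OH, isopropyl) and C5 (ring‑fusion CH) complete the five‑membered ring; C6, C7, C8 (methyl), C9, C10 complete the seven‑membered ring. β is the face of the C1 methyl, α the opposite face.

**Route**

Step 1
Reactants: 1 3-methylbutanal; 2 1-bromobutan-2-one
Product: 4 (±)-2-isopropyl-4-oxohexanal, via piperidine enamine 3 (not isolated)
Conditions: piperidine, K2CO3, 0 °C to rt; then 2, MeCN, 80 °C; then aq. AcOH/NaOAc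
Reagents that add atoms: none
Why: Stork enamine alkylation, in which the aldehyde enamine is C‑alkylated by the α‑bromo ketone and hydrolysed to the γ‑keto aldehyde; the new centre is racemic and is erased in step 3.

Step 2
Reactants: 4 (±)-2-isopropyl-4-oxohexanal
Product: 5 (±)-4-isopropyl-2-methylcyclopent-2-en-1-one
Conditions: KOH (2 %), MeOH/H2O, reflux
Reagents that add atoms: none
Why: Intramolecular aldol condensation, in which only the ethyl‑ketone CH2 can close a five‑membered ring onto the aldehyde.

Step 3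
Reactants: 5 (±)-4-isopropyl-2-methylcyclopent-2-en-1-one
Product: 7 (S)-4-hydroxy-4-isopropyl-2-methylcyclopent-2-en-1-one, via γ-hydroperoxide 6 (not isolated)
Conditions: 9-amino-9-deoxy-epi-quinidine or 9-amino-9-deoxy-epi-quinine (20 mol %, the pseudoenantiomer that gives the drawn configuration), CF3CO2H (40 mol %), 5,10,15,20-tetraphenylporphyrin (1 mol %), O2 (1 atm), white LEDs, CHCl3, −20 °C; then Me2S, 0 °C
Reagents that add atoms: dioxygen O=O
Why: Proposed new method: the primary‑amine salt converts both enantiomers of 5 into one linear dienamine, a catalyst‑bound 1‑aminocyclopentadiene in which C4 is planar; singlet oxygen adds [4+2] across its termini C2 and C4 on the face left open by the catalyst, the amino endoperoxide collapses to the γ‑hydroperoxy iminium ion (this forms the C4–O bond and sets the S centre), and hydrolysis plus Me2S reduction give 7, with γ‑selectivity enforced because only C2 and C4 end the ring diene and the acid keeping the quinuclidine protonated so that it does not quench singlet oxygen; the closest known reactions are the dienamine [4+2] γ‑amination of enals with azodicarboxylates and the amino‑acid‑catalysed α‑oxygenation of carbonyl compounds with singlet oxygen.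

Step 4
Reactants: 8 1,3-dithiane; 9 3-chloro-2-methylprop-1-ene
Product: 11 2-(2-methylallyl)-1,3-dithiane, via 2-lithio-1,3-dithiane 10 (not isolated)
Conditions: n-BuLi, THF, −30 °C; then 9, −78 °C to rt
Reagents that add atoms: none
Why: Corey–Seebach alkylation of the lithiated dithiane by the allylic chloride gives the masked acyl anion that will become C6–C8.

Step 5
Reactants: 7 (S)-4-hydroxy-4-isopropyl-2-methylcyclopent-2-en-1-one; 11 2-(2-methylallyl)-1,3-dithiane; 12 allyl bromide
Product: 16 (4S)-2-allyl-4-hydroxy-4-isopropyl-2-methyl-3-[2-(2-methylallyl)-1,3-dithian-2-yl]cyclopentan-1-one (dithianyl cis to OH; allyl trans to dithianyl), via lithiated dithiane 13 (not isolated), via lithium alkoxide 14 (not isolated), via dilithium enolate 15 (not isolated)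
Conditions: 11, n-BuLi, THF, −30 °C, then DMPU, −78 °C; add 7 premixed with LiN(SiMe3)2 (1.0 equiv, THF, −78 °C); then 12, −78 to −30 °C; NH4Cl
Reagents that add atoms: none
Why: Michael addition–enolate alkylation (three‑component coupling), in which the dithiane anion adds 1,4 to C5 anti to the isopropyl group and syn to the lithium alkoxide, and the C1 enolate is then allylated anti to the bulky dithianyl group, so the quaternary C1 carries allyl trans to C6 and methyl cis to the C4 oxygen.

Step 6
Reactants: 16 three-component adduct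
Product: 17 4β-hydroxy-6,6-(propane-1,3-diyldisulfanediyl)dauc-8-en-2-one (5αH; trans-fused)
Conditions: second-generation Grubbs catalyst RuCl2(=CHPh)(PCy3)(H2IMes) (5 mol %), toluene (5 mM), 80 °C
Reagents that add atoms: none
Why: Ring‑closing metathesis of the allyl and 2‑methylallyl arms, which sit trans on the cyclopentane, closes the trans‑fused cycloheptene with the trisubstituted C8=C9 bond without touching a stereocentre.

Step 7
Reactants: 17 dithiane-protected hydroxy ketone
Product: 18 4β-hydroxydauc-8-ene-2,6-dione (5αH)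
Conditions: MeI, CaCO3, MeCN/H2O (9:1), 45 °C
Reagents that add atoms: water O
Why: Dithioacetal hydrolysis by S‑methylation under buffered, near‑neutral conditions spares the retro‑aldol‑prone bis(β‑hydroxy ketone) and the β,γ‑unsaturated ketone.

Step 8
Reactants: 18 4β-hydroxydauc-8-ene-2,6-dione
Product: 19 dauc-8-ene-2β,4β,6β-triol (5αH)
Conditions: Zn(BH4)2 (stock solution in Et2O), −20 to 0 °C; aq. NH4Cl
Reagents that add atoms: none
Why: Chelation‑controlled reduction of both β‑hydroxy ketones (Oishi‑type Zn(BH4)2 reduction), in which zinc bridges the C4 oxygen and each carbonyl on the β face and hydride adds from the α face, anti to the angular methyl, to give the 2β and 6β alcohols.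

Step 9
Reactants: 19 dauc-8-ene-2β,4β,6β-triol; 20 acetic anhydride
Product: 23 2β-acetoxydauc-8-ene-4β,6β-diol (5αH), via phenylboronate 21 (not isolated), via boronate acetate 22 (not isolated)
Conditions: PhB(OH)2 (1.05 equiv), MgSO4, CH2Cl2, rt; then 20, pyridine, 4-(dimethylamino)pyridine (cat.), 0 °C to rt; then pinacol, rt
Reagents that add atoms: none
Why: Regioselective acylation under transient boronate protection, in which the 4,6‑syn‑1,3‑diol forms a six‑membered phenylboronate (the 2,4‑alternative would be a strained bridged bicycle), only the 2‑OH is acetylated, and pinacol transesterification frees the diol.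

Step 10
Reactants: 23 2β-acetoxydauc-8-ene-4β,6β-diol
Product: 24 2β-acetoxy-8β,9β-epoxydaucane-4β,6β-diol (5αH)
Conditions: VO(acac)2 (5 mol %), t-BuOOH (1.5 equiv), CH2Cl2, 0 °C to rt
Reagents that add atoms: tert-butyl hydroperoxide CC(C)(C)OO
Why: Hydroxyl‑directed epoxidation (Sharpless–Michaelson vanadium/t‑BuOOH), in which the homoallylic 6β‑OH binds vanadium and delivers oxygen to the β face of C8=C9, setting C8 and C9 cis to the C6 oxygen.

Step 11
Reactants: 24 2β-acetoxy-8β,9β-epoxydaucane-4β,6β-diol; 25 3,4-dimethoxybenzoyl chloride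
Product: 26 2β-acetoxy-8β,9β-epoxy-4β-hydroxy-5αH-daucan-6β-yl 3,4-dimethoxybenzoate (CNP0330776.1)
Conditions: 25, Et3N, 4-(dimethylamino)pyridine, CH2Cl2, 40 °C
Reagents that add atoms: none
Why: Acyl‑transfer esterification catalysed by 4‑(dimethylamino)pyridine acylates the only secondary hydroxyl, while the tertiary 4‑OH and the epoxide do not react.

**Compound list**

1 | 3-methylbutanal | CC(C)CC=O | starting material
2 | 1-bromobutan-2-one | CCC(=O)CBr | starting material
3 | (E)-1-(3-methylbut-1-en-1-yl)piperidine | CC(C)/C=C/N1CCCCC1 | intermediate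
4 | (±)-2-isopropyl-4-oxohexanal | CCC(=O)CC(C(C)C)C=O | intermediate
5 | (±)-4-isopropyl-2-methylcyclopent-2-en-1-one | CC1=CC(C(C)C)CC1=O | intermediate
6 | (S)-4-hydroperoxy-4-isopropyl-2-methylcyclopent-2-en-1-one | CC(C)[C@@]1(OO)CC(=O)C(C)=C1 | intermediate
7 | (S)-4-hydroxy-4-isopropyl-2-methylcyclopent-2-en-1-one | CC(C)[C@@]1(O)CC(=O)C(C)=C1 | intermediate
8 | 1,3-dithiane | C1CSCSC1 | starting material
9 | 3-chloro-2-methylprop-1-ene | CC(=C)CCl | starting material
10 | 2-lithio-1,3-dithiane | [Li]C1SCCCS1 | intermediate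
11 | 2-(2-methylallyl)-1,3-dithiane | CC(=C)CC1SCCCS1 | intermediate
12 | allyl bromide | C=CCBr | starting material
13 | 2-lithio-2-(2-methylallyl)-1,3-dithiane | [Li]C1(CC(C)=C)SCCCS1 | intermediate
14 | lithium alkoxide of 7 | CC(C)[C@@]1(O[Li])CC(=O)C(C)=C1 | intermediate
15 | dilithium enolate alkoxide (Michael adduct; dithianyl cis to OLi at C4) | CC(C)[C@@]1(O[Li])CC(O[Li])=C(C)[C@@H]1C1(CC(C)=C)SCCCS1 | intermediate
16 | (4S)-2-allyl-4-hydroxy-4-isopropyl-2-methyl-3-[2-(2-methylallyl)-1,3-dithian-2-yl]cyclopentan-1-one (dithianyl cis to OH, allyl trans to dithianyl) | C=CC[C@]1(C)C(=O)C[C@](O)(C(C)C)[C@H]1C1(CC(C)=C)SCCCS1 | intermediate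
17 | 4β-hydroxy-6,6-(propane-1,3-diyldisulfanediyl)dauc-8-en-2-one (5αH) | CC1=CC[C@]2(C)C(=O)C[C@](O)(C(C)C)[C@H]2C2(C1)SCCCS2 | intermediate
18 | 4β-hydroxydauc-8-ene-2,6-dione (5αH) | CC1=CC[C@]2(C)C(=O)C[C@](O)(C(C)C)[C@H]2C(=O)C1 | intermediate
19 | dauc-8-ene-2β,4β,6β-triol (5αH) | CC1=CC[C@]2(C)[C@@H](O)C[C@](O)(C(C)C)[C@H]2[C@@H](O)C1 | intermediate
20 | acetic anhydride | CC(=O)OC(C)=O | starting material
21 | 4,6-O-(phenylboranediyl) derivative of 19 | CC1=CC[C@]2(C)[C@@H](O)C[C@@]3(C(C)C)OB(c4ccccc4)O[C@@H](C1)[C@@H]23 | intermediate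
22 | 2β-acetate of 21 | CC1=CC[C@]2(C)[C@@H](OC(C)=O)C[C@@]3(C(C)C)OB(c4ccccc4)O[C@@H](C1)[C@@H]23 | intermediate
23 | 2β-acetoxydauc-8-ene-4β,6β-diol (5αH) | CC1=CC[C@]2(C)[C@@H](OC(C)=O)C[C@](O)(C(C)C)[C@H]2[C@@H](O)C1 | intermediate
24 | 2β-acetoxy-8β,9β-epoxydaucane-4β,6β-diol (5αH) | O[C@H]1C[C@@]2(C)O[C@H]2C[C@]2(C)[C@@H](OC(C)=O)C[C@](O)(C(C)C)[C@@H]12 | intermediate
25 | 3,4-dimethoxybenzoyl chloride | COc1ccc(C(Cl)=O)cc1OC | starting material
26 | 2β-acetoxy-8β,9β-epoxy-4β-hydroxy-5αH-daucan-6β-yl 3,4-dimethoxybenzoate (CNP0330776.1) | COc1ccc(C(=O)O[C@H]2C[C@@]3(C)O[C@H]3C[C@]3(C)[C@@H](OC(C)=O)C[C@](O)(C(C)C)[C@@H]23)cc1OC | target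

**Step count and risks**

Total step count: 11. Longest linear sequence: 10 steps (steps 1, 2, 3, 5, 6, 7, 8, 9, 10, 11 from 3-methylbutanal); step 4 is a one-step side branch.

Steps most likely to fail:

Step 3 (the proposed new γ‑oxygenation). The cross‑conjugated dienamine may compete, the catalyst may be bleached, and the level of induction is untested. The fallback uses known chemistry only and sets out from 5. Ketalisation with ethane‑1,2‑diol and TsOH (benzene, Dean–Stark) moves the double bond out of conjugation and gives (±)-7-isopropyl-9-methyl-1,4-dioxaspiro[4.4]non-7-ene F1. Shi epoxidation of this trisubstituted cyclopentene with 1,2:4,5-di-O-isopropylidene-β-L-erythro-2,3-hexodiulo-2,6-pyranose (ent‑Shi ketone) and KHSO5 (as 2KHSO5·KHSO4·K2SO4, K2CO3 buffer, MeCN/dimethoxymethane, 0 °C) gives 7,8-epoxy-7-isopropyl-9-methyl-1,4-dioxaspiro[4.4]nonane F2, with the epoxide oxygen on the face that becomes the S hydroxyl. Aqueous HCl in THF removes the ketal, and the β,γ‑epoxy ketone opens by β‑elimination to 7, where the route is rejoined.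

Step 5 (three‑component coupling). The β‑carbon is flanked by the quaternary carbinol, so the bulky dithiane anion may add 1,2 or not at all. The fallback sets out from 7 and delivers C6 from the C4 oxygen instead. Silylation with (bromomethyl)chlorodimethylsilane (imidazole, DMF) gives (S)-4-{[(bromomethyl)dimethylsilyl]oxy}-4-isopropyl-2-methylcyclopent-2-en-1-one F3. Heating with allyltributylstannane and AIBN (benzene, 80 °C) causes 5‑exo radical cyclisation onto C5 and allyl transfer to the C1 radical (Stork silicon tether, Keck allylation), giving the cis‑fused oxasilolane ketone F4 with allyl trans to the new C5–C6 bond. Tamao–Fleming oxidation (H2O2, KF, KHCO3) gives (4S)-2-allyl-4-hydroxy-3-(hydroxymethyl)-4-isopropyl-2-methylcyclopentan-1-one F5. Oxidation with TEMPO and PhI(OAc)2 gives the corresponding 3-carbaldehyde F6. 2‑Methylallylboronic acid pinacol ester adds to the aldehyde only and gives the 3-(1-hydroxy-3-methylbut-3-enyl) ketone F7. Dess–Martin periodinane gives (4S)-2-allyl-4-hydroxy-4-isopropyl-2-methyl-3-(3-methylbut-3-enoyl)cyclopentan-1-one F8. Ring‑closing metathesis with the second‑generation Grubbs catalyst RuCl2(=CHPh)(PCy3)(H2IMes) then gives 18, where the route is rejoined.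

Step 9 (boronate‑masked acetylation). The boronate may not discriminate cleanly between the 4,6‑ and 2,4‑diol pairs, or the 2‑OH may acetylate sluggishly next to the quaternary carbon. The fallback sets out from 17 and differentiates the two carbinols by the order of unmasking. Zn(BH4)2 reduces the only free ketone to 6,6-(propane-1,3-diyldisulfanediyl)dauc-8-ene-2β,4β-diol F9. Ac2O, pyridine and 4‑(dimethylamino)pyridine give 2β-acetoxy-6,6-(propane-1,3-diyldisulfanediyl)dauc-8-en-4β-ol F10. MeI and CaCO3 in aqueous MeCN unmask 2β-acetoxy-4β-hydroxydauc-8-en-6-one F11. Zn(BH4)2 at −40 °C reduces the C6 ketone under chelation by the 4‑OH without touching the acetate and gives 23, where the route is rejoined.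

Further compounds
F1 | step 3 | (±)-7-isopropyl-9-methyl-1,4-dioxaspiro[4.4]non-7-ene | CC1C=C(C(C)C)CC12OCCO2
F2 | step 3 | 7,8-epoxy-7-isopropyl-9-methyl-1,4-dioxaspiro[4.4]nonane (C9 epimers) | CC(C)[C@@]12CC3(OCCO3)C(C)[C@@H]1O2
F3 | step 5 | (S)-4-{[(bromomethyl)dimethylsilyl]oxy}-4-isopropyl-2-methylcyclopent-2-en-1-one | CC(C)[C@@]1(O[Si](C)(C)CBr)CC(=O)C(C)=C1
F4 | step 5 | cis-fused oxasilolane ketone (C1 allyl trans to C5–C6 bond) | C=CC[C@]1(C)C(=O)C[C@@]2(C(C)C)O[Si](C)(C)C[C@@H]12
F5 | step 5 | (4S)-2-allyl-4-hydroxy-3-(hydroxymethyl)-4-isopropyl-2-methylcyclopentan-1-one | C=CC[C@]1(C)C(=O)C[C@](O)(C(C)C)[C@H]1CO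
F6 | step 5 | (4S)-2-allyl-4-hydroxy-4-isopropyl-2-methyl-3-formylcyclopentan-1-one | C=CC[C@]1(C)C(=O)C[C@](O)(C(C)C)[C@H]1C=O
F7 | step 5 | (4S)-2-allyl-4-hydroxy-3-(1-hydroxy-3-methylbut-3-enyl)-4-isopropyl-2-methylcyclopentan-1-one (carbinol epimers) | C=CC[C@]1(C)C(=O)C[C@](O)(C(C)C)[C@H]1C(O)CC(C)=C
F8 | step 5 | (4S)-2-allyl-4-hydroxy-4-isopropyl-2-methyl-3-(3-methylbut-3-enoyl)cyclopentan-1-one | C=CC[C@]1(C)C(=O)C[C@](O)(C(C)C)[C@H]1C(=O)CC(C)=C
F9 | step 9 | 6,6-(propane-1,3-diyldisulfanediyl)dauc-8-ene-2β,4β-diol | CC1=CC[C@]2(C)[C@@H](O)C[C@](O)(C(C)C)[C@H]2C2(C1)SCCCS2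
F10 | step 9 | 2β-acetoxy-6,6-(propane-1,3-diyldisulfanediyl)dauc-8-en-4β-ol | CC1=CC[C@]2(C)[C@@H](OC(C)=O)C[C@](O)(C(C)C)[C@H]2C2(C1)SCCCS2
F11 | step 9 | 2β-acetoxy-4β-hydroxydauc-8-en-6-one | CC1=CC[C@]2(C)[C@@H](OC(C)=O)C[C@](O)(C(C)C)[C@H]2C(=O)C1
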